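**Retrosynthetic overview**

1. The route rests on ring E (C1 = the carbon bound to the ether oxygen of ring D; C3, C4, C5 = the three hydroxylated carbons). Its oxygens at C1, C3 and C5 stand 1,3,5, so C3–C4–C5 come from a methoxymalonyl unit and C6–C1–C2 from a 3-aryloxybut-2-enoyl unit already bound to the ring D oxygen.
2. Key disconnection: the C2–C3 bond of ring E, closed by Claisen attack of the methyl-derived dienolate carbon on an ester. A second methoxycarbonyl group on C4 removes the acidic hydrogen there and leaves as dimethyl carbonate on aromatisation.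
3. The D–O–E ether is made by oxa-Michael addition of the ring D phenol to methyl but-2-ynoate, not by aryl coupling. The ring D phenol comes from 3-hydroxy-4,5-dimethoxybenzaldehyde by Dakin-type oxidation and benzylation.
4. The A–B–C bromide is assembled from three bought arenes by two copper-catalysed ether couplings, a ring C bromination and a Dakin-type oxidation. It is joined to the debenzylated D–E phenol by a last Ullmann coupling.
5. Ring order: rings A–D are bought as arenes and ring E is the only ring built (step 8). Cleavage of thirteen methyl ethers ends the route.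

Key step: step 8

Remark on the chemistry: the target has no stereocentre. The quaternary carbon of intermediate 13 forms as a racemate and is lost in the same flask. Only the E geometry of the enol ether double bond in 8, 9, 11 and 12 is specified. Compounds 1, 7, 10, 17, 18 and 23 are taken as catalogue compounds.

**Route**

Step 1
Reactants: 1 3-hydroxy-4,5-dimethoxybenzaldehyde
Product: 2 3,4-dimethoxy-5-(methoxymethoxy)benzaldehyde
Conditions: NaH, DMF, 0 °C; then MOMCl, 0 → 23 °C
Reagents that add atoms: chloromethyl methyl ether, COCCl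
Why: Williamson-type O-alkylation of the sodium phenoxide masks the oxygen that will later carry ring E, so that the second phenol can be unveiled and benzylated separately.

Step 2
Reactants: 2 3,4-dimethoxy-5-(methoxymethoxy)benzaldehyde
Product: 4 3,4-dimethoxy-5-(methoxymethoxy)phenol, via aryl formate 3 (not isolated)
Conditions: mCPBA, CH2Cl2, 0 → 23 °C; then K2CO3 (cat.), MeOH, 23 °C
Reagents that add atoms: 3-chloroperbenzoic acid, OOC(=O)c1cccc(Cl)c1
Why: In this Baeyer–Villiger (Dakin-type) oxidation the electron-rich trialkoxyaryl group should migrate in preference to hydrogen, and the aryl formate is methanolysed under conditions that leave the MOM acetal untouched.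

Step 3
Reactants: 4 3,4-dimethoxy-5-(methoxymethoxy)phenol
Product: 5 5-(benzyloxy)-1,2-dimethoxy-3-(methoxymethoxy)benzene
Conditions: BnBr, K2CO3, DMF, 23 °C
Reagents that add atoms: benzyl bromide, BrCc1ccccc1
Why: Williamson benzylation of the only free phenol places the hydrogenolysable group on the oxygen that will later bind ring C.

Step 4
Reactants: 5 5-(benzyloxy)-1,2-dimethoxy-3-(methoxymethoxy)benzene
Product: 6 5-(benzyloxy)-2,3-dimethoxyphenol
Conditions: HCl (cat.), MeOH, 50 °C
Reagents that add atoms: none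
Why: Acid-catalysed acetal exchange with methanol removes the MOM group while benzyl and methyl aryl ethers are stable.

Step 5
Reactants: 6 5-(benzyloxy)-2,3-dimethoxyphenol; 7 methyl but-2-ynoate
Product: 8 methyl (2E)-3-[5-(benzyloxy)-2,3-dimethoxyphenoxy]but-2-enoate
Conditions: K2CO3 (0.3 equiv), DMF, 70 °C
Reagents that add atoms: none
Why: Base-catalysed oxa-Michael addition of the phenoxide to the ynoate forms the D–O–E ether at the β-carbon, and under these equilibrating conditions the E isomer (aryloxy trans to the ester, methyl cis to the carbonyl) should predominate.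

Step 6
Reactants: 8 methyl (2E)-3-[5-(benzyloxy)-2,3-dimethoxyphenoxy]but-2-enoate
Product: 9 (2E)-3-[5-(benzyloxy)-2,3-dimethoxyphenoxy]but-2-enoic acid
Conditions: LiOH, THF/MeOH/H2O, 40 °C; then 1 M HCl to pH 3, 0 °C
Reagents that add atoms: lithium hydroxide, [Li+].[OH-]
Why: Saponification at the acyl carbon is the classical way to 3-aryloxycrotonic acids, and the β-methyl group shields the enol ether carbon against addition–elimination.

Step 7
Reactants: 9 (2E)-3-[5-(benzyloxy)-2,3-dimethoxyphenoxy]but-2-enoic acid; 10 dimethyl 2-methoxypropanedioate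
Product: 12 dimethyl 2-{(2E)-3-[5-(benzyloxy)-2,3-dimethoxyphenoxy]but-2-enoyl}-2-methoxypropanedioate, via acid chloride 11 (not isolated)
Conditions: (COCl)2, DMF (cat.), CH2Cl2, 0 → 23 °C, evaporate; then 10, NaH, THF, 0 °C, add crude 11, 0 → 23 °C
Reagents that add atoms: none
Why: C-acylation of the sodium enolate of the methoxymalonate by the acid chloride gives a triacylmethane with no acidic hydrogen, so one equivalent of base suffices, and the E geometry holds the acyl carbon away from ring D so that Friedel–Crafts closure is not possible.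

Step 8
Reactants: 12 dimethyl 2-{(2E)-3-[5-(benzyloxy)-2,3-dimethoxyphenoxy]but-2-enoyl}-2-methoxypropanedioate
Product: 14 5-[5-(benzyloxy)-2,3-dimethoxyphenoxy]-2-methoxybenzene-1,3-diol, via cyclised diketo ester 13 (not isolated)
Conditions: LiN(SiMe3)2 (2.2 equiv), THF, −78 → 0 °C (12 added slowly to the base); then MeOH as co-solvent, 23 °C; 1 M HCl
Reagents that add atoms: none
Why: The malonyl carbon of 12 is quaternary, so LiN(SiMe3)2 can only remove a methyl hydrogen, giving the dienolate O–C=CH–C(OAr)=CH2, whose terminal carbon adds to one of the two equivalent methoxycarbonyl groups and expels methoxide; this forms the C2–C3 bond and closes ring E in a 6-(enolendo)-exo-trig Claisen (Dieckmann-type) condensation. The closest known reaction type is the base-mediated Claisen cyclisation of 3,5-dioxo esters and their β-alkoxy enone forms to phloroglucinols and resorcinols. Diketo ester 13 is deprotonated at its ring CH2, and the lithium methoxide set free then attacks the remaining ester on the quaternary carbon in a retro-Claisen step that releases dimethyl carbonate and the aromatic bis-phenoxide of 14, with aromatisation as the driving force. The quaternary carbon of 13 is a transient stereocentre, formed as a racemate and erased here, so nothing has to be controlled. The step needs C-acylation through the γ-carbon: attack through the α-carbon or the enolate oxygen would give four-membered rings, and the E geometry (or rotation about the C–C single bond of the dienolate) brings the CH2 terminus within reach of the ester. The second ester is essential, because in a simple α-methoxy β-keto ester the hydrogen between ketone and ester would be lost first and the ester would become an unreactive enolate.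

Step 9
Reactants: 14 5-[5-(benzyloxy)-2,3-dimethoxyphenoxy]-2-methoxybenzene-1,3-diol
Product: 15 5-(benzyloxy)-1,2-dimethoxy-3-(3,4,5-trimethoxyphenoxy)benzene
Conditions: MeI, K2CO3, DMF, 23 °C
Reagents that add atoms: iodomethane, CI
Why: Williamson O-methylation of both phenols turns ring E into a 3,4,5-trimethoxyphenyl group, the central position between the two hydroxyls being blocked against C-alkylation by the methoxy group.

Step 10
Reactants: 15 5-(benzyloxy)-1,2-dimethoxy-3-(3,4,5-trimethoxyphenoxy)benzene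
Product: 16 3,4-dimethoxy-5-(3,4,5-trimethoxyphenoxy)phenol
Conditions: H2 (1 atm), 10% Pd/C, EtOAc/MeOH, 23 °C
Reagents that add atoms: none
Why: Catalytic hydrogenolysis cleaves only the benzylic C–O bond and leaves the diaryl ether and the methyl ethers intact.

Step 11
Reactants: 17 3,4,5-trimethoxyphenol; 18 4-bromo-3,5-dimethoxybenzaldehyde
Product: 19 3,5-dimethoxy-4-(3,4,5-trimethoxyphenoxy)benzaldehyde
Conditions: CuI (10 mol%), N,N-dimethylglycine hydrochloride (30 mol%), Cs2CO3, 1,4-dioxane, 100 °C
Reagents that add atoms: none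
Why: In this Ullmann-type diaryl ether synthesis the bromide para to the formyl group is activated, and the unhindered electron-rich phenoxide should tolerate the two flanking methoxy groups.

Step 12
Reactants: 19 3,5-dimethoxy-4-(3,4,5-trimethoxyphenoxy)benzaldehyde
Product: 20 4-(2-bromo-3,4,5-trimethoxyphenoxy)-3,5-dimethoxybenzaldehyde
Conditions: NBS (1.0 equiv), MeCN, 0 °C
Reagents that add atoms: N-bromosuccinimide, O=C1CCC(=O)N1Br
Why: Electrophilic aromatic bromination should take place only on ring C, whose two equivalent free positions are ortho and para to oxygen, while ring B is deactivated by its formyl group.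

Step 13
Reactants: 20 4-(2-bromo-3,4,5-trimethoxyphenoxy)-3,5-dimethoxybenzaldehyde
Product: 22 4-(2-bromo-3,4,5-trimethoxyphenoxy)-3,5-dimethoxyphenol, via aryl formate 21 (not isolated)
Conditions: mCPBA, CH2Cl2, 23 °C; then K2CO3 (cat.), MeOH, 23 °C
Reagents that add atoms: 3-chloroperbenzoic acid, OOC(=O)c1cccc(Cl)c1
Why: Baeyer–Villiger (Dakin-type) oxidation of a 3,4,5-trioxygenated benzaldehyde proceeds with aryl migration and turns the formyl group of ring B into the phenol that will bind ring A.

Step 14
Reactants: 22 4-(2-bromo-3,4,5-trimethoxyphenoxy)-3,5-dimethoxyphenol; 23 2-iodo-1,3,5-trimethoxybenzene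
Product: 24 2-[4-(2-bromo-3,4,5-trimethoxyphenoxy)-3,5-dimethoxyphenoxy]-1,3,5-trimethoxybenzene
Conditions: CuI (10 mol%), picolinic acid (20 mol%), K3PO4, DMSO, 90 °C
Reagents that add atoms: none
Why: In this Ullmann-type coupling the unhindered phenol should react with the aryl iodide, which at this temperature enters the copper cycle well before the hindered, unactivated bromide on ring C.

Step 15
Reactants: 16 3,4-dimethoxy-5-(3,4,5-trimethoxyphenoxy)phenol; 24 2-[4-(2-bromo-3,4,5-trimethoxyphenoxy)-3,5-dimethoxyphenoxy]-1,3,5-trimethoxybenzene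
Product: 25 2-[4-(2-{3,4-dimethoxy-5-(3,4,5-trimethoxyphenoxy)phenoxy}-3,4,5-trimethoxyphenoxy)-3,5-dimethoxyphenoxy]-1,3,5-trimethoxybenzene
Conditions: CuI (20 mol%), 2,2,6,6-tetramethylheptane-3,5-dione (40 mol%), Cs2CO3, NMP, 120 °C
Reagents that add atoms: none
Why: Ullmann diaryl ether synthesis with a diketone ligand is suited to electron-rich, ortho-substituted aryl bromides, and the phenol 16 has two free ortho positions.

Step 16
Reactants: 25 the tridecamethyl ether named in step 15
Product: 26 4-[3,4-dihydroxy-5-(3,4,5-trihydroxyphenoxy)phenoxy]-5-[2,6-dihydroxy-4-(2,4,6-trihydroxyphenoxy)phenoxy]benzene-1,2,3-triol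
Conditions: BBr3 (excess), CH2Cl2, −78 → 23 °C; then H2O, 0 °C, under argon
Reagents that add atoms: none
Why: Lewis-acid ether cleavage by BBr3 proceeds by bromide attack at the methyl carbon of each aryl methyl ether, a path not open to the four diaryl ether bonds.

**Compound list**

1 | 3-hydroxy-4,5-dimethoxybenzaldehyde | COc1cc(C=O)cc(O)c1OC | starting material
2 | 3,4-dimethoxy-5-(methoxymethoxy)benzaldehyde | COCOc1cc(C=O)cc(OC)c1OC | intermediate
3 | 3,4-dimethoxy-5-(methoxymethoxy)phenyl formate | COCOc1cc(OC=O)cc(OC)c1OC | intermediate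
4 | 3,4-dimethoxy-5-(methoxymethoxy)phenol | COCOc1cc(O)cc(OC)c1OC | intermediate
5 | 5-(benzyloxy)-1,2-dimethoxy-3-(methoxymethoxy)benzene | COCOc1cc(OCc2ccccc2)cc(OC)c1OC | intermediate
6 | 5-(benzyloxy)-2,3-dimethoxyphenol | Oc1cc(OCc2ccccc2)cc(OC)c1OC | intermediate
7 | methyl but-2-ynoate | CC#CC(=O)OC | starting material
8 | methyl (2E)-3-[5-(benzyloxy)-2,3-dimethoxyphenoxy]but-2-enoate | COC(=O)/C=C(\C)Oc1cc(OCc2ccccc2)cc(OC)c1OC | intermediate
9 | (2E)-3-[5-(benzyloxy)-2,3-dimethoxyphenoxy]but-2-enoic acid | OC(=O)/C=C(\C)Oc1cc(OCc2ccccc2)cc(OC)c1OC | intermediate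
10 | dimethyl 2-methoxypropanedioate (dimethyl methoxymalonate) | COC(=O)C(OC)C(=O)OC | starting material
11 | (2E)-3-[5-(benzyloxy)-2,3-dimethoxyphenoxy]but-2-enoyl chloride | ClC(=O)/C=C(\C)Oc1cc(OCc2ccccc2)cc(OC)c1OC | intermediate
12 | dimethyl 2-{(2E)-3-[5-(benzyloxy)-2,3-dimethoxyphenoxy]but-2-enoyl}-2-methoxypropanedioate | COC(=O)C(OC)(C(=O)OC)C(=O)/C=C(\C)Oc1cc(OCc2ccccc2)cc(OC)c1OC | intermediate
13 | methyl 4-[5-(benzyloxy)-2,3-dimethoxyphenoxy]-1-methoxy-2,6-dioxocyclohex-3-ene-1-carboxylate (racemic) | COC(=O)C1(OC)C(=O)CC(Oc2cc(OCc3ccccc3)cc(OC)c2OC)=CC1=O | intermediate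
14 | 5-[5-(benzyloxy)-2,3-dimethoxyphenoxy]-2-methoxybenzene-1,3-diol | Oc1cc(Oc2cc(OCc3ccccc3)cc(OC)c2OC)cc(O)c1OC | intermediate
15 | 5-(benzyloxy)-1,2-dimethoxy-3-(3,4,5-trimethoxyphenoxy)benzene | COc1cc(Oc2cc(OCc3ccccc3)cc(OC)c2OC)cc(OC)c1OC | intermediate
16 | 3,4-dimethoxy-5-(3,4,5-trimethoxyphenoxy)phenol | COc1cc(Oc2cc(O)cc(OC)c2OC)cc(OC)c1OC | intermediate
17 | 3,4,5-trimethoxyphenol | COc1cc(O)cc(OC)c1OC | starting material
18 | 4-bromo-3,5-dimethoxybenzaldehyde | O=Cc1cc(OC)c(Br)c(OC)c1 | starting material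
19 | 3,5-dimethoxy-4-(3,4,5-trimethoxyphenoxy)benzaldehyde | O=Cc1cc(OC)c(Oc2cc(OC)c(OC)c(OC)c2)c(OC)c1 | intermediate
20 | 4-(2-bromo-3,4,5-trimethoxyphenoxy)-3,5-dimethoxybenzaldehyde | O=Cc1cc(OC)c(Oc2cc(OC)c(OC)c(OC)c2Br)c(OC)c1 | intermediate
21 | 4-(2-bromo-3,4,5-trimethoxyphenoxy)-3,5-dimethoxyphenyl formate | O=COc1cc(OC)c(Oc2cc(OC)c(OC)c(OC)c2Br)c(OC)c1 | intermediate
22 | 4-(2-bromo-3,4,5-trimethoxyphenoxy)-3,5-dimethoxyphenol | Oc1cc(OC)c(Oc2cc(OC)c(OC)c(OC)c2Br)c(OC)c1 | intermediate
23 | 2-iodo-1,3,5-trimethoxybenzene | COc1cc(OC)c(I)c(OC)c1 | starting material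
24 | 2-[4-(2-bromo-3,4,5-trimethoxyphenoxy)-3,5-dimethoxyphenoxy]-1,3,5-trimethoxybenzene | COc1cc(OC)c(Oc2cc(OC)c(Oc3cc(OC)c(OC)c(OC)c3Br)c(OC)c2)c(OC)c1 | intermediate
25 | 2-[4-(2-{3,4-dimethoxy-5-(3,4,5-trimethoxyphenoxy)phenoxy}-3,4,5-trimethoxyphenoxy)-3,5-dimethoxyphenoxy]-1,3,5-trimethoxybenzene (tridecamethyl ether of 26) | COc1cc(OC)c(Oc2cc(OC)c(Oc3cc(OC)c(OC)c(OC)c3Oc3cc(OC)c(OC)c(Oc4cc(OC)c(OC)c(OC)c4)c3)c(OC)c2)c(OC)c1 | intermediate
26 | 4-[3,4-dihydroxy-5-(3,4,5-trihydroxyphenoxy)phenoxy]-5-[2,6-dihydroxy-4-(2,4,6-trihydroxyphenoxy)phenoxy]benzene-1,2,3-triol | Oc1cc(O)c(Oc2cc(O)c(Oc3cc(O)c(O)c(O)c3Oc3cc(O)c(O)c(Oc4cc(O)c(O)c(O)c4)c3)c(O)c2)c(O)c1 | target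

**Step count and risks**

Total step count: 16. Longest linear sequence: 12 steps (steps 1–10, 15, 16); the A–B–C branch is steps 11–14.

Step 8 is the most likely to fail. Removal of the methyl hydrogen may be too slow, or the methoxide released by the first closed molecules may cleave the acyl–malonate bond of 12 that has not yet been deprotonated, so that open-chain fragments form instead of ring E. Adding 12 to excess base at −78 °C is meant to convert all of it to the dienolate before closure starts. The fallback gives up building ring E and introduces it as a finished arene. It sets out from phenol 6, which is coupled with purchased 5-bromo-1,2,3-trimethoxybenzene (COc1cc(Br)cc(OC)c1OC) under Ullmann conditions (CuI, picolinic acid, K3PO4, DMSO, 90 °C). This should give 15 directly, where the route is rejoined. The fallback makes no compound outside the list (F0).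

Step 15 is the second risk. Copper insertion into the bromide of 24, which is flanked by a methoxy group and the bulky ring B aryloxy group, may be slow, so that hydrodebromination of 24 and decay of phenol 16 take over. The fallback forms the C–D ether first on a formyl-activated ring C and then adds rings B and A one at a time. It sets out from 16:

- 16 is coupled with purchased 2-bromo-3,4,5-trimethoxybenzaldehyde (O=Cc1cc(OC)c(OC)c(OC)c1Br) with CuI, N,N-dimethylglycine hydrochloride and Cs2CO3 in dioxane at 100 °C; the ortho-formyl group assists the coupling. This should give 2-[3,4-dimethoxy-5-(3,4,5-trimethoxyphenoxy)phenoxy]-3,4,5-trimethoxybenzaldehyde F1.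
- mCPBA in CH2Cl2 should convert it into 2-[3,4-dimethoxy-5-(3,4,5-trimethoxyphenoxy)phenoxy]-3,4,5-trimethoxyphenyl formate F2, and K2CO3 (cat.) in MeOH should then give 2-[3,4-dimethoxy-5-(3,4,5-trimethoxyphenoxy)phenoxy]-3,4,5-trimethoxyphenol F3.
- Coupling of this phenol with 18 under the conditions of step 11 should give 4-{2-[3,4-dimethoxy-5-(3,4,5-trimethoxyphenoxy)phenoxy]-3,4,5-trimethoxyphenoxy}-3,5-dimethoxybenzaldehyde F4.
- A second oxidation with mCPBA should lead through 4-{2-[3,4-dimethoxy-5-(3,4,5-trimethoxyphenoxy)phenoxy]-3,4,5-trimethoxyphenoxy}-3,5-dimethoxyphenyl formate F5 to 4-{2-[3,4-dimethoxy-5-(3,4,5-trimethoxyphenoxy)phenoxy]-3,4,5-trimethoxyphenoxy}-3,5-dimethoxyphenol F6 after methanolysis.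
- Coupling with 23 under the conditions of step 14 should give 25, where the route is rejoined.

Step 7 is the third risk. The enoyl chloride 11 may isomerise about its double bond and then close onto the electron-rich ring D, or lose HCl to a ketene, before it meets the hindered enolate. The fallback attaches the acyl group to the malonate before the aryl ether exists. It sets out from 6. Purchased but-2-ynoic acid (CC#CC(O)=O) is converted with (COCl)2 and DMF (cat.) in CH2Cl2 into but-2-ynoyl chloride F7. This is added to the sodium enolate of 10 (NaH, THF, 0 °C) and should give dimethyl 2-(but-2-ynoyl)-2-methoxypropanedioate F8. Oxa-Michael addition of phenol 6 to this ynone (DABCO cat., CH2Cl2, 0 °C) should give 12, where the route is rejoined.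

**Further compounds**

F0 | step 8 | none | none
F1 | step 15 | 2-[3,4-dimethoxy-5-(3,4,5-trimethoxyphenoxy)phenoxy]-3,4,5-trimethoxybenzaldehyde | O=Cc1cc(OC)c(OC)c(OC)c1Oc1cc(OC)c(OC)c(Oc2cc(OC)c(OC)c(OC)c2)c1
F2 | step 15 | 2-[3,4-dimethoxy-5-(3,4,5-trimethoxyphenoxy)phenoxy]-3,4,5-trimethoxyphenyl formate | O=COc1cc(OC)c(OC)c(OC)c1Oc1cc(OC)c(OC)c(Oc2cc(OC)c(OC)c(OC)c2)c1
F3 | step 15 | 2-[3,4-dimethoxy-5-(3,4,5-trimethoxyphenoxy)phenoxy]-3,4,5-trimethoxyphenol | Oc1cc(OC)c(OC)c(OC)c1Oc1cc(OC)c(OC)c(Oc2cc(OC)c(OC)c(OC)c2)c1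
F4 | step 15 | 4-{2-[3,4-dimethoxy-5-(3,4,5-trimethoxyphenoxy)phenoxy]-3,4,5-trimethoxyphenoxy}-3,5-dimethoxybenzaldehyde | O=Cc1cc(OC)c(Oc2cc(OC)c(OC)c(OC)c2Oc2cc(OC)c(OC)c(Oc3cc(OC)c(OC)c(OC)c3)c2)c(OC)c1
F5 | step 15 | 4-{2-[3,4-dimethoxy-5-(3,4,5-trimethoxyphenoxy)phenoxy]-3,4,5-trimethoxyphenoxy}-3,5-dimethoxyphenyl formate | O=COc1cc(OC)c(Oc2cc(OC)c(OC)c(OC)c2Oc2cc(OC)c(OC)c(Oc3cc(OC)c(OC)c(OC)c3)c2)c(OC)c1
F6 | step 15 | 4-{2-[3,4-dimethoxy-5-(3,4,5-trimethoxyphenoxy)phenoxy]-3,4,5-trimethoxyphenoxy}-3,5-dimethoxyphenol | Oc1cc(OC)c(Oc2cc(OC)c(OC)c(OC)c2Oc2cc(OC)c(OC)c(Oc3cc(OC)c(OC)c(OC)c3)c2)c(OC)c1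
F7 | step 7 | but-2-ynoyl chloride | CC#CC(Cl)=O
F8 | step 7 | dimethyl 2-(but-2-ynoyl)-2-methoxypropanedioate | COC(=O)C(OC)(C(=O)OC)C(=O)C#CC
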